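**Retrosynthetic overview** (ring numbering: O1, C2 bearing CO2Me, C3 bearing the aryl group, C4 bearing the benzylidene, C5 = lactone C=O; the target is 2,3-cis, 4Z)
1. Target ⇒ its tetra-O-benzyl ether; global debenzylation is the last step.
2. Lactone O1–C5 ⇒ syn γ-hydroxy diester; the γ-lactone is the only ring and closes in the same flask, right after the key C–C bond.
3. Key disconnection C2–C3 with allylic transposition: methyl glyoxylate + a 1,3-diaryl-2-(alkoxycarbonyl)allyl metal. The allyl metal is a β-acyl carbanion (homoenolate) equivalent, so two carbons that are normally both electrophilic are joined; this one step sets both stereocentres and the Z-alkene.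
4. Allyl metal ⇒ (E)-α-benzylcinnamate, by deprotonation and Li→Cr(III) exchange ⇒ aldol condensation of a 3-arylpropanoate with 3,4-bis(benzyloxy)benzaldehyde.
5. 3-Arylpropanoate ⇒ dihydrocaffeic acid + benzyl bromide.

Assumption: the (S,S)-bis(oxazolinyl)carbazole ligand is taken to direct attack to the Si face of the aldehyde; if the opposite sense is found, its (R,R)-antipode is used with nothing else changed.

**Step 1**
Reactants: 1 3-(3,4-dihydroxyphenyl)propanoic acid (dihydrocaffeic acid)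
Product: 2 benzyl 3-[3,4-bis(benzyloxy)phenyl]propanoate
Conditions: BnBr (3.3 equiv), K2CO3 (4 equiv), DMF, N2, 60 °C
Reagents that add atoms: benzyl bromide, BrCc1ccccc1
Why: Williamson ether synthesis and carboxylate O-alkylation, in which K2CO3 deprotonates both phenols and the acid and the anions displace bromide from benzyl bromide (SN2); no stereocentre is involved.

**Step 2**
Reactants: 2 benzyl 3-[3,4-bis(benzyloxy)phenyl]propanoate; 3 3,4-bis(benzyloxy)benzaldehyde
Product: 5 benzyl (2E)-2-[3,4-bis(benzyloxy)benzyl]-3-[3,4-bis(benzyloxy)phenyl]prop-2-enoate, via aldol acetate 4 (not isolated)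
Conditions: LDA (1.1 equiv), THF, −78 °C; 3; Ac2O (1.5 equiv), −78 → 0 °C; DBU (3 equiv), rt
Reagents that add atoms: none
Why: Directed aldol condensation, in which the lithium ester enolate of 2 adds to 3, the aldolate is trapped as acetate 4 and DBU-promoted E1cB elimination gives the conjugated trisubstituted alkene as the thermodynamically favoured E isomer (aryl trans to the ester); no stereocentre remains.

**Step 3**
Reactants: 5 benzyl (2E)-2-[3,4-bis(benzyloxy)benzyl]-3-[3,4-bis(benzyloxy)phenyl]prop-2-enoate; 6 methyl glyoxylate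
Product: 10 methyl (2S,3R,4Z)-4-[3,4-bis(benzyloxy)benzylidene]-3-[3,4-bis(benzyloxy)phenyl]-5-oxooxolane-2-carboxylate, via allyllithium 7 (not isolated), via allylchromium(III) complex 8 (not isolated), via hydroxy diester 9 (not isolated)
Conditions: LDA (1.05 equiv), THF, −78 °C; [CrCl2(L)(THF)] (1.15 equiv, L = (S,S)-1,8-bis(4-isopropyl-4,5-dihydrooxazol-2-yl)-3,6-diphenylcarbazol-9-ide), −78 → −30 °C; 6 (2 equiv, freshly distilled monomer), −30 → 0 °C, dark; aq. NH4Cl; then p-TsOH·H2O (10 mol %), CH2Cl2, rt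
Reagents that add atoms: none
Why: Proposed new method: LDA removes a proton from the doubly activated (benzylic and allylic) CH2 of 5 to give the 1,3-diaryl-2-(alkoxycarbonyl)allyl anion 7, a homoenolate equivalent whose nucleophilic carbon is the cinnamate β-carbon, and Li→Cr(III) exchange gives 8, the kind of allylchromium(III) species that operates in catalytic asymmetric Nozaki–Hiyama–Kishi 2-(alkoxycarbonyl)allylations (closest known reaction type; Dreiding–Schmidt-type lactone synthesis); 8 adds through its γ-carbon to the aldehyde of 6 in a chair transition state with CO2Me equatorial, the γ-aryl axial because the (E)-cinnamate geometry of 8 is kept (hence 3,4-syn in 9 and 2,3-cis in 10) and the α-aryl equatorial to avoid a 1,3-diaxial clash with it (hence the Z-benzylidene), while the ligand selects the Si face of the aldehyde and so sets (3R,4S) in 9, and acid-catalysed lactonisation with loss of benzyl alcohol then gives 10 without touching either stereocentre.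

**Step 4**
Reactants: 10 methyl (2S,3R,4Z)-4-[3,4-bis(benzyloxy)benzylidene]-3-[3,4-bis(benzyloxy)phenyl]-5-oxooxolane-2-carboxylate
Product: 11 methyl (2S,3R,4Z)-4-(3,4-dihydroxybenzylidene)-3-(3,4-dihydroxyphenyl)-5-oxooxolane-2-carboxylate (CNP0143432.1)
Conditions: BCl3 (1 M in CH2Cl2, 10 equiv), pentamethylbenzene (15 equiv), CH2Cl2, −78 °C, dark; MeOH quench at −78 °C
Reagents that add atoms: none
Why: Lewis-acid debenzylation with a non-Lewis-basic cation scavenger, in which BCl3 activates the aryl benzyl ethers and pentamethylbenzene captures the benzyl cations by Friedel–Crafts alkylation at −78 °C, conditions (no base, no hydrogen, no light) under which the methyl ester, the lactone, the Z-alkene and both stereocentres are left untouched.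

**Compound list**
1 | 3-(3,4-dihydroxyphenyl)propanoic acid | OC(=O)CCc1ccc(O)c(O)c1 | starting material
2 | benzyl 3-[3,4-bis(benzyloxy)phenyl]propanoate | O=C(CCc1ccc(OCc2ccccc2)c(OCc2ccccc2)c1)OCc1ccccc1 | intermediate
3 | 3,4-bis(benzyloxy)benzaldehyde | O=Cc1ccc(OCc2ccccc2)c(OCc2ccccc2)c1 | starting material
4 | benzyl 3-acetoxy-2-[3,4-bis(benzyloxy)benzyl]-3-[3,4-bis(benzyloxy)phenyl]propanoate (diastereomer mixture, not isolated) | CC(=O)OC(c1ccc(OCc2ccccc2)c(OCc2ccccc2)c1)C(Cc1ccc(OCc2ccccc2)c(OCc2ccccc2)c1)C(=O)OCc1ccccc1 | intermediate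
5 | benzyl (2E)-2-[3,4-bis(benzyloxy)benzyl]-3-[3,4-bis(benzyloxy)phenyl]prop-2-enoate | O=C(OCc1ccccc1)/C(Cc1ccc(OCc2ccccc2)c(OCc2ccccc2)c1)=C/c1ccc(OCc2ccccc2)c(OCc2ccccc2)c1 | intermediate
6 | methyl glyoxylate | COC(=O)C=O | starting material
7 | {1,3-bis[3,4-bis(benzyloxy)phenyl]-2-(benzyloxycarbonyl)allyl}lithium (σ-form drawn, not isolated) | [Li]C(c1ccc(OCc2ccccc2)c(OCc2ccccc2)c1)/C(=C\c1ccc(OCc2ccccc2)c(OCc2ccccc2)c1)C(=O)OCc1ccccc1 | intermediate
8 | chlorido{1,3-bis[3,4-bis(benzyloxy)phenyl]-2-(benzyloxycarbonyl)allyl}chromium(III) (S,S)-1,8-bis(4-isopropyl-4,5-dihydrooxazol-2-yl)-3,6-diphenylcarbazolide (σ-allyl form, Cr-bearing carbon labile, oxazoline N→Cr bonds not drawn, not isolated) | Cl[Cr](C(c1ccc(OCc2ccccc2)c(OCc2ccccc2)c1)/C(=C\c1ccc(OCc2ccccc2)c(OCc2ccccc2)c1)C(=O)OCc1ccccc1)n1c2c(C3=N[C@@H](C(C)C)CO3)cc(-c3ccccc3)cc2c2cc(-c3ccccc3)cc(C3=N[C@@H](C(C)C)CO3)c12 | intermediate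
9 | 1-benzyl 5-methyl (2Z,3R,4S)-2-[3,4-bis(benzyloxy)benzylidene]-3-[3,4-bis(benzyloxy)phenyl]-4-hydroxypentanedioate (not isolated) | COC(=O)[C@@H](O)[C@H](c1ccc(OCc2ccccc2)c(OCc2ccccc2)c1)/C(=C/c1ccc(OCc2ccccc2)c(OCc2ccccc2)c1)C(=O)OCc1ccccc1 | intermediate
10 | methyl (2S,3R,4Z)-4-[3,4-bis(benzyloxy)benzylidene]-3-[3,4-bis(benzyloxy)phenyl]-5-oxooxolane-2-carboxylate | COC(=O)[C@H]1OC(=O)/C(=C\c2ccc(OCc3ccccc3)c(OCc3ccccc3)c2)[C@H]1c1ccc(OCc2ccccc2)c(OCc2ccccc2)c1 | intermediate
11 | methyl (2S,3R,4Z)-4-(3,4-dihydroxybenzylidene)-3-(3,4-dihydroxyphenyl)-5-oxooxolane-2-carboxylate | COC(=O)[C@H]1OC(=O)/C(=C\c2ccc(O)c(O)c2)[C@H]1c1ccc(O)c(O)c1 | target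

**Totals:** 4 steps; longest linear sequence 4 steps (1 → 2 → 5 → 10 → 11).

**Steps most likely to fail**

Step 3. The chair addition may not follow the predicted course (2,3-trans lactone, E-benzylidene or low ee), and Cr(III) may oxidise the electron-rich anion 7 by single-electron transfer, giving allyl dimers. The fallback sets out from 3 and comes back at 10, and makes the same C–C bond with a carbene-derived homoenolate instead. Wittig homologation of 3 with (triphenylphosphoranylidene)acetaldehyde gives (E)-3-[3,4-bis(benzyloxy)phenyl]prop-2-enal F1. With a chiral aminoindanol-derived N-mesityl triazolylidene (DBU, THF), F1 forms a Breslow homoenolate that adds to 6 and lactonises to the cis lactone methyl (2S,3S)-3-[3,4-bis(benzyloxy)phenyl]-5-oxooxolane-2-carboxylate F2. Kinetic enolisation at the ring CH2 (LiHMDS, −78 °C), aldol addition to 3 and acetylation give the β-acetoxy lactone methyl (2S,3S)-4-{acetoxy[3,4-bis(benzyloxy)phenyl]methyl}-3-[3,4-bis(benzyloxy)phenyl]-5-oxooxolane-2-carboxylate F3. DBU elimination gives the E-benzylidene lactone methyl (2S,3R,4E)-4-[3,4-bis(benzyloxy)benzylidene]-3-[3,4-bis(benzyloxy)phenyl]-5-oxooxolane-2-carboxylate F4, and 365 nm irradiation with chromatographic recycling of F4 gives the Z isomer 10.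

Step 4. Four benzyl ethers may not all cleave at −78 °C, and Lewis acid or light may erode the Z geometry. The fallback sets out from 10 and comes back at 11: the ethers are cleaved by protic acidolysis (TFA, thioanisole, pentamethylbenzene, rt) without regard to alkene geometry. The resulting mixture contains methyl (2S,3R,4E)-4-(3,4-dihydroxybenzylidene)-3-(3,4-dihydroxyphenyl)-5-oxooxolane-2-carboxylate F5. The geometry is then corrected by 365 nm photoisomerisation and reverse-phase HPLC with recycling of F5, which gives 11.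

Step 2. Retro-aldol of the electron-rich aldolate or poor E/Z control in the elimination may lower the yield. The fallback sets out from 3 and comes back at 5, and builds the alkene by olefination instead. Knoevenagel condensation of 3 with benzyl (dimethoxyphosphoryl)acetate (TiCl4, N-methylmorpholine, THF) gives benzyl 3-[3,4-bis(benzyloxy)phenyl]-2-(dimethoxyphosphoryl)prop-2-enoate F6. Conjugate reduction with NaBH4 gives benzyl 3-[3,4-bis(benzyloxy)phenyl]-2-(dimethoxyphosphoryl)propanoate F7. Horner–Wadsworth–Emmons reaction of F7 (NaH, THF) with a second equivalent of 3 gives 5.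

**Further compounds**
F1 | step 3 | (E)-3-[3,4-bis(benzyloxy)phenyl]prop-2-enal | O=C/C=C/c1ccc(OCc2ccccc2)c(OCc2ccccc2)c1
F2 | step 3 | methyl (2S,3S)-3-[3,4-bis(benzyloxy)phenyl]-5-oxooxolane-2-carboxylate | COC(=O)[C@H]1OC(=O)C[C@H]1c1ccc(OCc2ccccc2)c(OCc2ccccc2)c1
F3 | step 3 | methyl (2S,3S)-4-{acetoxy[3,4-bis(benzyloxy)phenyl]methyl}-3-[3,4-bis(benzyloxy)phenyl]-5-oxooxolane-2-carboxylate (diastereomer mixture) | COC(=O)[C@H]1OC(=O)C(C(OC(C)=O)c2ccc(OCc3ccccc3)c(OCc3ccccc3)c2)[C@H]1c1ccc(OCc2ccccc2)c(OCc2ccccc2)c1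
F4 | step 3 | methyl (2S,3R,4E)-4-[3,4-bis(benzyloxy)benzylidene]-3-[3,4-bis(benzyloxy)phenyl]-5-oxooxolane-2-carboxylate | COC(=O)[C@H]1OC(=O)/C(=C/c2ccc(OCc3ccccc3)c(OCc3ccccc3)c2)[C@H]1c1ccc(OCc2ccccc2)c(OCc2ccccc2)c1
F5 | step 4 | methyl (2S,3R,4E)-4-(3,4-dihydroxybenzylidene)-3-(3,4-dihydroxyphenyl)-5-oxooxolane-2-carboxylate | COC(=O)[C@H]1OC(=O)/C(=C/c2ccc(O)c(O)c2)[C@H]1c1ccc(O)c(O)c1
F6 | step 2 | benzyl 3-[3,4-bis(benzyloxy)phenyl]-2-(dimethoxyphosphoryl)prop-2-enoate (E/Z mixture) | COP(=O)(OC)C(=Cc1ccc(OCc2ccccc2)c(OCc2ccccc2)c1)C(=O)OCc1ccccc1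
F7 | step 2 | benzyl 3-[3,4-bis(benzyloxy)phenyl]-2-(dimethoxyphosphoryl)propanoate (racemic) | COP(=O)(OC)C(Cc1ccc(OCc2ccccc2)c(OCc2ccccc2)c1)C(=O)OCc1ccccc1
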